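## The problem

Compound 17 has no stereocentre, so the task is regiochemistry on a crowded arene and the survival of delicate oxygen functions. Its core is a 2-hydroxy-1,4-naphthoquinone (ring C, C1 to C4) fused to a benzenoid ring B whose four open positions all differ. C5 bears a hydroxyl peri to the C4 carbonyl, C6 the 2,4-dihydroxy-6-methylbenzoyl group (ring A), C7 a methylene arm ending in a 4-hydroxy-2-pyranone (ring D), and C8 a hydrogen. The ketone between ring A and C6 has all four ortho positions filled (C5–OH, C7–CH2, C2'–OH, C6'–CH3). It therefore cannot be expected from acylation of a finished naphthalene or from an aryl metal and a carbonyl partner, and this bond decides the strategy. Ring C must carry its hydroxyl at C2, beside the carbonyl that is peri to C8–H, which fixes the oxygen pattern of the arene from which the quinone is released. The hydroxyquinone, the hydroxypyranone (acidic, nucleophilic at its C3, opened by base), the doubly activated methylene between rings B and D and the resorcinol ring A would not survive enolate, carbene or oxidant chemistry unprotected, so they should travel as methyl ethers and be freed last. Nothing has to be relayed stereochemically; the two stereogenic intermediates (8 and 14) are racemic and are flattened again. The enabling feature is the sequence C5(OH)–C6(aroyl)–C7(alkyl)–C8(H): C5 and C7 are the carbonyl and α-carbon of a 2-substituted indan-1-one, C8 is its benzylic CH2, and C6 is one extra carbon that can be slipped into the enol double bond with the ring A acyl group already attached.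

## Retrosynthesis

**17 to 16.** Four O–CH3 bonds are cut last: C2' and C4' of ring A, C2 of the quinone and C4 of ring D. Methyl ethers are chosen over benzyl or silyl groups because they pass through every earlier step and two of the four are vinylogous esters that cleave easily. Precursor 16 differs from 17 only in these ethers. The forward step has to cleave them with a boron trihalide without adding halide to the quinone.

**16 to 15.** The two quinone carbonyls are traced back to the para pair of methoxy groups of a 1,2,4-trimethoxy ring. Carrying a quinone through enolate and carbene chemistry is not an option, and a free triol would oxidise uncontrolled. Naphthol 15 is fully aromatic and stable. The forward oxidation must take the most electron-rich ring, keep the C2 methoxy group and leave the free C5 hydroxyl alone.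

**15 to 9 and 13.** This is the central cut: C5–C6 and C6–C7 are broken and C6 leaves with bromine, the aroyl group and a carbene valence, so that ring B collapses to the enol ether of an indanone.
- Cutting C6–CO instead would ask for a Friedel–Crafts or Fries acylation that prefers the open C8, or for an aryl metal addition blocked by four ortho groups.
- Cutting C5–C6 and C7–C8 leads to an anhydride annulation with a longer fragment synthesis (Alternative 3).
- Here the hindered carbon is assembled from an unhindered alkene in 9 and a two-carbon unit on ring A in 13.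
- The forward step needs a carbenoid that selects the enol ether among several π systems, closes through carbon, and then loses bromide with ring expansion.

**13 to 12, 11 and 10.** The C–Br bond and the bond between the carbonyl and the diazo carbon are cut. Commercial acid 10 gives chloride 11, a one-carbon diazo reagent gives diazoketone 12, and 13 is made from 12 just before use. The hindered carbonyl is thus only ever attacked by a small nucleophile.

**9 to 8, then 5 and 7 (7 from 6).** The O–Si bond and the bond between indanone C2 and the ring D methylene are cut. An acetate arm to be elaborated later was weighed and set aside: it would need carboxyl activation next to the ortho aroyl ketone, polyanion chemistry on a free naphthol, and a free hydroxypyranone under the ring C oxidant. Bringing ring D complete as its methyl ether, from commercial 6 by way of bromide 7, removes four late steps. The alkylation must stop at one substitution. The enolisation of 8 can give only one enol ether because the ketone has a single α-hydrogen.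

**5 to 3, then 1 and 2.** The aryl–CH2 and aryl–CO bonds of the five-membered ring are cut. Acylation of 1 occurs at its most nucleophilic carbon and ring closure of 3 at the only free ortho position, so the 4,5,7-trimethoxy pattern of 5 is fixed without isomers. This pattern, not the 4,6,7 one, places the future C3–H of ring C correctly.

## Roads not taken

**Alternative 1:** The cut goes through ring A (C1'–C2' and C1'–C6'), leaving the ketone carbon on C6 as part of an acetyl group. Forward, silyl enol ether A2 would add through carbon to the methyl-bearing α-carbon of 2,4-dimethoxy-6-methylpyrylium tetrafluoroborate A3. The 2H-pyran would open to a dienyl ester, and K2CO3 in methanol would close C1' onto the ester carbonyl to give phenol A1.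
- Merits: the hindered diaryl ketone is again never made by joining two arenes; A1 has C2'–OH already free and ring D in place; conversion of pyrylium salts into benzenes by carbon nucleophiles is an established reaction class. In precedent this road is ahead of the chosen one.
- Weak points: it does not address ring B. A2 is a naphthalene with six different substituents and an acyl group at the same crowded C6, which is the original problem in a smaller form. A3 has three electrophilic carbons and an acidic methyl group, and a bulky nucleophile is more likely to attack the methoxy-bearing positions than the carbon that must become quaternary. The base step also exposes the ring D methylene.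
- Comparison: the chosen plan sets against the better precedent that it makes ring B and the C6–CO attachment in one step from an indanone four steps from commercial material.

**Alternative 2:** The cut is C1'–C6' of ring A. Naphthyl tetraketone A5 would close in dilute aqueous KOH by aldol attack of C1' on the terminal acetyl carbonyl, and loss of water would give resorcinol A4.
- Merits: the closure is biomimetic and mild, and ring A appears with both hydroxyls free. No aryl ether on ring A has to be cleaved at the end, which is a real advantage over the chosen plan.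
- Weak points: A5 has to come from acylation of a polyketone polyanion by a naphthoate whose carbonyl lies between two ortho substituents, the same steric problem again. The tetraketone can also close by Claisen condensation or through oxygen. The free resorcinol must then survive oxidation of ring C. The C7 arm in A4 is only a protected hydroxymethyl group, so ring D still costs several steps.
- Comparison: against the milder end of this road the chosen plan sets a much shorter sequence and a ring D that is complete before the key step.

**Alternative 3:** The cut is C5–C6 and C7–C8. NaH would form the enolate of 5,6,8-trimethoxyhomophthalic anhydride A7, which would add to ynone A8 in conjugate fashion (C8–C7), acylate (C6–C5), lose CO2 and give naphthol A6.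
- Merits: it forms ring B convergently with the aroyl group in place, regiochemistry follows from the conjugate addition, and anionic annulation of homophthalic anhydrides with acetylenic acceptors is well-known chemistry. In reliability of the ring-forming step this road is better than the chosen one.
- Weak points: A7 needs a longer synthesis than indanone 5. The γ-silyloxy ynone A8 is prone to propargyl–allenyl isomerisation and elimination under NaH. Ring D cannot ride on the ynone because its methylene would be too acidic, so A6 carries only CH2OTBS and the pyranone must be attached afterwards next to the hindered ketone.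
- Comparison: the chosen plan sets against the better precedent roughly half the step count, simpler fragments and a two-step endgame. It pays with one unprecedented step, for which a known-chemistry detour is given below.

Key step: step 8

Assumption: 17 is treated in the tautomeric form drawn (2-hydroxy-1,4-quinone, 4-hydroxy-2-pyranone); 8 and 14 are racemates whose stereocentres disappear within the route.

## Route

Step 1
Reactants: 1 1,2,4-trimethoxybenzene; 2 3-chloropropanoyl chloride
Product: 3 3-chloro-1-(2,4,5-trimethoxyphenyl)propan-1-one
Conditions: AlCl3, CH2Cl2, 0 °C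
Reagents that add atoms: none
Why: Friedel–Crafts acylation; 1 reacts at C5, para to the 2-methoxy and ortho to the 4-methoxy group, and the low temperature limits cleavage of the ortho ether by AlCl3.

Step 2
Reactants: 3 3-chloro-1-(2,4,5-trimethoxyphenyl)propan-1-one
Product: 5 4,5,7-trimethoxy-2,3-dihydro-1H-inden-1-one, via aryl vinyl ketone 4 (not isolated)
Conditions: conc. H2SO4, 85 °C
Reagents that add atoms: none
Why: Loss of HCl gives enone 4, whose protonated form closes by Nazarov-type 4π electrocyclisation (intramolecular Friedel–Crafts alkylation) onto the only free ortho carbon; the same closure is the usual route to 4,7-dimethoxyindan-1-one from the 2,5-dimethoxyphenyl analogue.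

Step 3
Reactants: 6 4-methoxy-6-methyl-2H-pyran-2-one
Product: 7 6-(bromomethyl)-4-methoxy-2H-pyran-2-one
Conditions: NBS, (PhCO2)2 (cat.), CCl4, reflux
Reagents that add atoms: N-bromosuccinimide, O=C1CCC(=O)N1Br
Why: Wohl–Ziegler radical bromination of the allylic-type 6-methyl group, a known preparation of this bromide; radical conditions spare the ring C3–H that polar bromination would attack.

Step 4
Reactants: 5 4,5,7-trimethoxy-2,3-dihydro-1H-inden-1-one; 7 6-(bromomethyl)-4-methoxy-2H-pyran-2-one
Product: 8 4,5,7-trimethoxy-2-[(4-methoxy-2-oxo-2H-pyran-6-yl)methyl]-2,3-dihydro-1H-inden-1-one (racemic)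
Conditions: LiN(SiMe3)2, THF, -78 °C; then 7, -78 to 0 °C
Reagents that add atoms: none
Why: SN2 alkylation of the lithium enolate of 5 (only C2 can enolise) by an activated primary bromide; a slight excess of enolate and low temperature should limit double alkylation, and the new C2 stereocentre is racemic and is erased in step 5.

Step 5
Reactants: 8 4,5,7-trimethoxy-2-[(4-methoxy-2-oxo-2H-pyran-6-yl)methyl]-2,3-dihydro-1H-inden-1-one
Product: 9 6-({3-[tert-butyl(dimethyl)silyl]oxy-4,6,7-trimethoxy-1H-inden-2-yl}methyl)-4-methoxy-2H-pyran-2-one
Conditions: TBSOTf, Et3N, CH2Cl2, 0 °C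
Reagents that add atoms: tert-butyldimethylsilyl trifluoromethanesulfonate, CC(C)(C)[Si](C)(C)OS(=O)(=O)C(F)(F)F
Why: Soft enolisation with a silyl triflate and an amine silylates the ketone, whose single α-hydrogen allows only one, tetrasubstituted, enol ether; the vinylogous ester of ring D is not enolised under these conditions.

Step 6
Reactants: 10 2,4-dimethoxy-6-methylbenzoic acid
Product: 11 2,4-dimethoxy-6-methylbenzoyl chloride
Conditions: (COCl)2, DMF (cat.), CH2Cl2, 0 °C to rt
Reagents that add atoms: oxalyl chloride, O=C(Cl)C(=O)Cl
Why: Acid chloride formation through the Vilsmeier-type chloroiminium species; electron-rich, hindered benzoic acids react readily and the chloride is used crude.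

Step 7
Reactants: 11 2,4-dimethoxy-6-methylbenzoyl chloride
Product: 12 2-diazo-1-(2,4-dimethoxy-6-methylphenyl)ethan-1-one
Conditions: CH2N2 (excess), Et2O, 0 °C to rt
Reagents that add atoms: diazomethane, C=[N+]=[N-]
Why: Acylation of diazomethane (first stage of the Arndt–Eistert sequence); a second equivalent takes up HCl, no ketene can form for lack of an α-hydrogen, and di-ortho-substituted aroyl chlorides are known to undergo this reaction.

Step 8
Reactants: 9 6-({3-[tert-butyl(dimethyl)silyl]oxy-4,6,7-trimethoxy-1H-inden-2-yl}methyl)-4-methoxy-2H-pyran-2-one; 12 2-diazo-1-(2,4-dimethoxy-6-methylphenyl)ethan-1-one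
Product: 15 6-{[3-(2,4-dimethoxy-6-methylbenzoyl)-4-hydroxy-5,7,8-trimethoxynaphthalen-2-yl]methyl}-4-methoxy-2H-pyran-2-one, via bromodiazoketone 13 (not isolated), via bromocyclopropane 14 (not isolated)
Conditions: 12 (2.5 equiv), NBS, DBU, CH2Cl2, 0 °C; cold SiO2 filtration; then 9, Rh2(esp)2 (2 mol %), CH2Cl2, -40 °C to rt
Reagents that add atoms: none
Why: Proposed new method: deprotonative bromination of 12 (NBS and DBU, as used for halodiazoacetates) should give 13, which Rh2(esp)2, the dirhodium complex of α,α,α',α'-tetramethyl-1,3-benzenedipropanoate, should convert into an electrophilic bromo(aroyl)carbenoid that adds to the electron-rich C2=C3 enol ether bond of 9 to give the fused silyloxy bromocyclopropane 14; the closest known reaction types are the dihalocarbene ring expansion of indanone silyl enol ethers to 2-halo-1-naphthols and the Rh2(esp)2-catalysed cyclopropanation and ring expansion of indenes and indoles with halodiazoacetates. Ring B closes in two stages, a [2+1] cyclopropanation followed by ionisation of bromide with disrotatory two-electron electrocyclic opening of the shared bond, pushed by the silyloxy oxygen. The six-membered oxocarbenium ion then gives its silyl group to bromide and the 4H-naphthalenone tautomerises to naphthol 15, so that C5–C6 and C6–C7 are formed with the aroyl group already on C6. No stereocentre survives, but the opening requires bromine on the concave face of 14 (cis to the ring bonds); the donor–acceptor bond between the silyloxy carbon and the carbene carbon can open and reclose, which should feed the unproductive epimer into the productive one. The step needs chemoselectivity for the enol ether over the pyranone and arene π systems and for closure through carbon, not through the carbonyl oxygen to a dihydrofuran. The silyl enol ether is by far the most nucleophilic alkene present, the aroyl carbonyl is twisted and shielded by its two ortho substituents, and only the cyclopropane path ends irreversibly in an aromatic ring. Ylide formation at the ortho methoxy group of the carbenoid should be reversible because methyl migrates poorly, and the excess of 12 covers what is lost that way.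

Step 9
Reactants: 15 6-{[3-(2,4-dimethoxy-6-methylbenzoyl)-4-hydroxy-5,7,8-trimethoxynaphthalen-2-yl]methyl}-4-methoxy-2H-pyran-2-one
Product: 16 6-(2,4-dimethoxy-6-methylbenzoyl)-5-hydroxy-2-methoxy-7-[(4-methoxy-2-oxo-2H-pyran-6-yl)methyl]naphthalene-1,4-dione
Conditions: (NH4)2Ce(NO3)6, MeCN/H2O, 0 °C
Reagents that add atoms: water, O
Why: Oxidative demethylation of the para-dimethoxy pair of the 1,2,4-trimethoxy ring by tetravalent cerium gives the 2-methoxy-1,4-quinone, the carbonyl oxygens coming from water; this ring is the most electron-rich, ring A and ring D are deactivated by their carbonyl groups, and 5-hydroxy-1,4-dimethoxynaphthalenes are known to give juglones under these conditions.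

Step 10
Reactants: 16 6-(2,4-dimethoxy-6-methylbenzoyl)-5-hydroxy-2-methoxy-7-[(4-methoxy-2-oxo-2H-pyran-6-yl)methyl]naphthalene-1,4-dione
Product: 17 6-(2,4-dihydroxy-6-methylbenzoyl)-2,5-dihydroxy-7-[(4-hydroxy-2-oxo-2H-pyran-6-yl)methyl]naphthalene-1,4-dione
Conditions: BBr3, CH2Cl2, -78 °C to rt; then H2O
Reagents that add atoms: none
Why: Lewis acid ether cleavage by BBr3 of the two ring A aryl methyl ethers and of the two vinylogous methyl esters (quinone C2, pyranone C4), the latter being the most labile; the product should be held as boron chelates until aqueous work-up.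

## Compound list

1 | 1,2,4-trimethoxybenzene | COc1ccc(OC)c(OC)c1 | starting material
2 | 3-chloropropanoyl chloride | O=C(Cl)CCCl | starting material
3 | 3-chloro-1-(2,4,5-trimethoxyphenyl)propan-1-one | COc1cc(OC)c(C(=O)CCCl)cc1OC | intermediate
4 | 1-(2,4,5-trimethoxyphenyl)prop-2-en-1-one | COc1cc(OC)c(C(=O)C=C)cc1OC | intermediate (not isolated)
5 | 4,5,7-trimethoxy-2,3-dihydro-1H-inden-1-one | COc1cc(OC)c2c(c1OC)CCC2=O | intermediate
6 | 4-methoxy-6-methyl-2H-pyran-2-one | COc1cc(C)oc(=O)c1 | starting material
7 | 6-(bromomethyl)-4-methoxy-2H-pyran-2-one | COc1cc(CBr)oc(=O)c1 | intermediate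
8 | 4,5,7-trimethoxy-2-[(4-methoxy-2-oxo-2H-pyran-6-yl)methyl]-2,3-dihydro-1H-inden-1-one (racemic) | COc1cc(CC2Cc3c(OC)c(OC)cc(OC)c3C2=O)oc(=O)c1 | intermediate
9 | 6-({3-[tert-butyl(dimethyl)silyl]oxy-4,6,7-trimethoxy-1H-inden-2-yl}methyl)-4-methoxy-2H-pyran-2-one | COc1cc(CC2=C(O[Si](C)(C)C(C)(C)C)c3c(OC)cc(OC)c(OC)c3C2)oc(=O)c1 | intermediate
10 | 2,4-dimethoxy-6-methylbenzoic acid | COc1cc(C)c(C(=O)O)c(OC)c1 | starting material
11 | 2,4-dimethoxy-6-methylbenzoyl chloride | COc1cc(C)c(C(=O)Cl)c(OC)c1 | intermediate
12 | 2-diazo-1-(2,4-dimethoxy-6-methylphenyl)ethan-1-one | COc1cc(C)c(C(=O)C=[N+]=[N-])c(OC)c1 | intermediate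
13 | 2-bromo-2-diazo-1-(2,4-dimethoxy-6-methylphenyl)ethan-1-one | COc1cc(C)c(C(=O)C(Br)=[N+]=[N-])c(OC)c1 | intermediate (not isolated)
14 | 6-{[1-bromo-1a-[tert-butyl(dimethyl)silyl]oxy-1-(2,4-dimethoxy-6-methylbenzoyl)-2,4,5-trimethoxy-1,1a-dihydrocyclopropa[a]inden-6a(6H)-yl]methyl}-4-methoxy-2H-pyran-2-one; racemate, cis-fused, bromine on the concave face and aroyl on the convex face (one enantiomer drawn) | COc1cc(OC)c2c(c1OC)C[C@@]3(Cc4cc(OC)cc(=O)o4)[C@](Br)(C(=O)c4c(C)cc(OC)cc4OC)[C@@]23O[Si](C)(C)C(C)(C)C | intermediate (not isolated)
15 | 6-{[3-(2,4-dimethoxy-6-methylbenzoyl)-4-hydroxy-5,7,8-trimethoxynaphthalen-2-yl]methyl}-4-methoxy-2H-pyran-2-one | COc1cc(Cc2cc3c(OC)c(OC)cc(OC)c3c(O)c2C(=O)c2c(C)cc(OC)cc2OC)oc(=O)c1 | intermediate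
16 | 6-(2,4-dimethoxy-6-methylbenzoyl)-5-hydroxy-2-methoxy-7-[(4-methoxy-2-oxo-2H-pyran-6-yl)methyl]naphthalene-1,4-dione | COc1cc(Cc2cc3c(c(O)c2C(=O)c2c(C)cc(OC)cc2OC)C(=O)C=C(OC)C3=O)oc(=O)c1 | intermediate
17 | 6-(2,4-dihydroxy-6-methylbenzoyl)-2,5-dihydroxy-7-[(4-hydroxy-2-oxo-2H-pyran-6-yl)methyl]naphthalene-1,4-dione | Cc1cc(O)cc(O)c1C(=O)c1c(Cc2cc(O)cc(=O)o2)cc2c(c1O)C(=O)C=C(O)C2=O | target

## Step count and risks

Total: 10 steps. Longest linear sequence: 7 steps (1, 2, 4, 5, 8, 9, 10, from 1,2,4-trimethoxybenzene); the ring A branch (steps 6 and 7) and the ring D branch (step 3) join it at steps 8 and 4.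

**Step 8 (key step, new method).**
- What may go wrong: ring A may be brominated or 13 may decay before it meets the catalyst. The zwitterionic adduct may close through oxygen, or the donor–acceptor cyclopropane may open with loss of silyl in place of bromide when bromine sits on the convex face. The carbenoid may also be consumed by reaction with its own ortho substituents.
- Fallback (known chemistry), setting out from 9 and 11: dibromocarbene from PhHgCBr3 (benzene, 80 °C) cyclopropanates the enol ether. The dibromocyclopropane always has one bromine on the concave face and should open to 6-[(3-bromo-4-hydroxy-5,7,8-trimethoxynaphthalen-2-yl)methyl]-4-methoxy-2H-pyran-2-one F1. O-Acylation with 11 (Et3N, DMAP, CH2Cl2) gives 2-bromo-5,6,8-trimethoxy-3-[(4-methoxy-2-oxo-2H-pyran-6-yl)methyl]naphthalen-1-yl 2,4-dimethoxy-6-methylbenzoate F2. Bromine–lithium exchange (t-BuLi, THF, -100 °C) then triggers an anionic Fries 1,3 oxygen-to-carbon acyl shift that delivers the aroyl group to C6 from the neighbouring oxygen and returns to the route at 15.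

**Step 2.**
- What may go wrong: ring closure may be slow, because the attacked carbon is activated by only one ortho methoxy group while two methoxy groups stabilise the protonated enone. Sulfonation or ether cleavage could then take over.
- Fallback, setting out from 1, which forms the other ring bond: bromination (NBS, MeCN) gives 1-bromo-2,4,5-trimethoxybenzene F3. LiN(i-Pr)2 (THF, -78 °C) removes the proton flanked by bromine and methoxy, and the aryllithium opens oxetane (BF3·OEt2) to 3-(2-bromo-3,5,6-trimethoxyphenyl)propan-1-ol F4. Oxidation (TEMPO, PhI(OAc)2, aqueous MeCN) gives 3-(2-bromo-3,5,6-trimethoxyphenyl)propanoic acid F5. Parham cycloacylation (n-BuLi, 2 equiv, THF, -100 °C) closes the aryl–carbonyl bond and comes back at 5.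

**Step 4.**
- What may go wrong: proton transfer between product and enolate may lead to double alkylation, or the enolate may attack the pyranone ring or deprotonate the bromide.
- Fallback, setting out from 6 and 5: SeO2 (dioxane, reflux) oxidises 6 to 4-methoxy-2-oxo-2H-pyran-6-carbaldehyde F6. Aldol condensation with 5 (piperidine, AcOH) gives (E)-4,5,7-trimethoxy-2-[(4-methoxy-2-oxo-2H-pyran-6-yl)methylidene]-2,3-dihydro-1H-inden-1-one F7. Conjugate reduction with [(Ph3P)CuH]6 comes back at 8.

**Step 9.**
- What may go wrong: oxidation may start at the free naphthol of ring B or at the activated methylene in place of clean oxidative demethylation of ring C.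
- Fallback, setting out from 15: acetylation (Ac2O, pyridine) gives 2-(2,4-dimethoxy-6-methylbenzoyl)-5,6,8-trimethoxy-3-[(4-methoxy-2-oxo-2H-pyran-6-yl)methyl]naphthalen-1-yl acetate F8. Oxidation with (NH4)2Ce(NO3)6 gives 2-(2,4-dimethoxy-6-methylbenzoyl)-6-methoxy-3-[(4-methoxy-2-oxo-2H-pyran-6-yl)methyl]-5,8-dioxo-5,8-dihydronaphthalen-1-yl acetate F9. Acid methanolysis (HCl, MeOH) of the peri acetate comes back at 16.

**Step 10.**
- What may go wrong: cleavage of the pyranone ether may be incomplete, or bromide may add to the quinone.
- Fallback, setting out from 15, which reverses the order: BBr3 in excess cleaves all seven methyl ethers to 6-{[3-(2,4-dihydroxy-6-methylbenzoyl)-4,5,7,8-tetrahydroxynaphthalen-2-yl]methyl}-4-hydroxy-2H-pyran-2-one F10. Its 1,2,4-trihydroxy ring should autoxidise in air (aqueous NaHCO3) to the hydroxyquinone, arriving at 17.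

## Further compounds

F1 | step 8 | 6-[(3-bromo-4-hydroxy-5,7,8-trimethoxynaphthalen-2-yl)methyl]-4-methoxy-2H-pyran-2-one | COc1cc(Cc2cc3c(OC)c(OC)cc(OC)c3c(O)c2Br)oc(=O)c1
F2 | step 8 | 2-bromo-5,6,8-trimethoxy-3-[(4-methoxy-2-oxo-2H-pyran-6-yl)methyl]naphthalen-1-yl 2,4-dimethoxy-6-methylbenzoate | COc1cc(Cc2cc3c(OC)c(OC)cc(OC)c3c(OC(=O)c3c(C)cc(OC)cc3OC)c2Br)oc(=O)c1
F3 | step 2 | 1-bromo-2,4,5-trimethoxybenzene | COc1cc(OC)c(Br)cc1OC
F4 | step 2 | 3-(2-bromo-3,5,6-trimethoxyphenyl)propan-1-ol | OCCCc1c(Br)c(OC)cc(OC)c1OC
F5 | step 2 | 3-(2-bromo-3,5,6-trimethoxyphenyl)propanoic acid | OC(=O)CCc1c(Br)c(OC)cc(OC)c1OC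
F6 | step 4 | 4-methoxy-2-oxo-2H-pyran-6-carbaldehyde | COc1cc(C=O)oc(=O)c1
F7 | step 4 | (E)-4,5,7-trimethoxy-2-[(4-methoxy-2-oxo-2H-pyran-6-yl)methylidene]-2,3-dihydro-1H-inden-1-one | COc1cc(OC)c2c(c1OC)C/C(=C\c1cc(OC)cc(=O)o1)C2=O
F8 | step 9 | 2-(2,4-dimethoxy-6-methylbenzoyl)-5,6,8-trimethoxy-3-[(4-methoxy-2-oxo-2H-pyran-6-yl)methyl]naphthalen-1-yl acetate | COc1cc(Cc2cc3c(OC)c(OC)cc(OC)c3c(OC(C)=O)c2C(=O)c2c(C)cc(OC)cc2OC)oc(=O)c1
F9 | step 9 | 2-(2,4-dimethoxy-6-methylbenzoyl)-6-methoxy-3-[(4-methoxy-2-oxo-2H-pyran-6-yl)methyl]-5,8-dioxo-5,8-dihydronaphthalen-1-yl acetate | COc1cc(Cc2cc3c(c(OC(C)=O)c2C(=O)c2c(C)cc(OC)cc2OC)C(=O)C=C(OC)C3=O)oc(=O)c1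
F10 | step 10 | 6-{[3-(2,4-dihydroxy-6-methylbenzoyl)-4,5,7,8-tetrahydroxynaphthalen-2-yl]methyl}-4-hydroxy-2H-pyran-2-one | Oc1cc(Cc2cc3c(O)c(O)cc(O)c3c(O)c2C(=O)c2c(C)cc(O)cc2O)oc(=O)c1
A1 | alternative 1 | (2-hydroxy-4-methoxy-6-methylphenyl){1,5,6,8-tetramethoxy-3-[(4-methoxy-2-oxo-2H-pyran-6-yl)methyl]naphthalen-2-yl}methanone | Cc1cc(OC)cc(O)c1C(=O)c1c(Cc2cc(OC)cc(=O)o2)cc2c(OC)c(OC)cc(OC)c2c1OC
A2 | alternative 1 | 4-methoxy-6-({4,5,7,8-tetramethoxy-3-[1-(trimethylsilyloxy)ethenyl]naphthalen-2-yl}methyl)-2H-pyran-2-one | C=C(O[Si](C)(C)C)c1c(Cc2cc(OC)cc(=O)o2)cc2c(OC)c(OC)cc(OC)c2c1OC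
A3 | alternative 1 | 2,4-dimethoxy-6-methylpyrylium tetrafluoroborate | COc1cc(C)[o+]c(OC)c1.F[B-](F)(F)F
A4 | alternative 2 | [3-(tert-butyldimethylsilyloxymethyl)-1,5,6,8-tetramethoxynaphthalen-2-yl](2,4-dihydroxy-6-methylphenyl)methanone | Cc1cc(O)cc(O)c1C(=O)c1c(CO[Si](C)(C)C(C)(C)C)cc2c(OC)c(OC)cc(OC)c2c1OC
A5 | alternative 2 | 1-[3-(tert-butyldimethylsilyloxymethyl)-1,5,6,8-tetramethoxynaphthalen-2-yl]octane-1,3,5,7-tetrone | CC(=O)CC(=O)CC(=O)CC(=O)c1c(CO[Si](C)(C)C(C)(C)C)cc2c(OC)c(OC)cc(OC)c2c1OC
A6 | alternative 3 | [3-(tert-butyldimethylsilyloxymethyl)-1-hydroxy-5,6,8-trimethoxynaphthalen-2-yl](2,4-dimethoxy-6-methylphenyl)methanone | Cc1cc(OC)cc(OC)c1C(=O)c1c(CO[Si](C)(C)C(C)(C)C)cc2c(OC)c(OC)cc(OC)c2c1O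
A7 | alternative 3 | 5,6,8-trimethoxy-1H-isochromene-1,3(4H)-dione | COc1cc(OC)c2c(c1OC)CC(=O)OC2=O
A8 | alternative 3 | 4-(tert-butyldimethylsilyloxy)-1-(2,4-dimethoxy-6-methylphenyl)but-2-yn-1-one | Cc1cc(OC)cc(OC)c1C(=O)C#CCO[Si](C)(C)C(C)(C)C
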